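**Strategy.** Polonidine A is cut through both pyrrole rings at C3–C3a and N1–C2. This exposes the five-carbon chain C2–C3–CH2–C3'–C2' as glutaraldehyde, with the bridging CH2 as its central carbon. A twofold Fischer indolisation of the glutaraldehyde bis-hydrazone of 1-(2-methylbut-3-yn-2-yl)-1-phenylhydrazine should close both pyrrole rings and form four skeletal bonds in one operation. The hydrazine, made from aniline in three steps, carries each N-substituent as the 1,1-dimethylpropargyl group, which resists ionisation in acid better than the tertiary allyl group. Lindlar semihydrogenation then gives the two 1,1-dimethylallyl groups.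

Key step: step 4

Remark: the target SMILES holds no stereocentre and no stereogenic double bond, so the compound is achiral and the route needs no stereocontrol; glutaraldehyde is taken as the commercial 50 wt% aqueous solution.

**Route**

Step 1
Reactants: 1 aniline (1.5 equiv); 2 3-chloro-3-methylbut-1-yne
Product: 3 N-(2-methylbut-3-yn-2-yl)aniline
Conditions: CuCl (10 mol%), Et3N (1.5 equiv), THF, N2, 0 °C → rt
Reagents that add atoms: none
Why: Copper-catalysed propargylic amination (Hennion-type substitution of a tertiary propargylic chloride through a copper acetylide/allenylidene) forms the hindered C–N bond without SN2 displacement, the bulk of the new substituent should stop a second alkylation, and working at or below room temperature avoids copper-promoted cyclisation to a dihydroquinoline.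

Step 2
Reactants: 3 N-(2-methylbut-3-yn-2-yl)aniline
Product: 4 N-(2-methylbut-3-yn-2-yl)-N-nitrosoaniline
Conditions: t-BuONO (1.5 equiv), CH2Cl2, rt (warm to 40 °C if slow); crude product carried on, handled as a presumed carcinogen
Reagents that add atoms: tert-butyl nitrite, CC(C)(C)ON=O
Why: N-Nitrosation of a secondary arylamine by NO+ transfer from an alkyl nitrite runs under neutral conditions, so neither Fischer–Hepp migration to the para position nor acid ionisation of the tertiary propargylic C–N bond is expected, and the alkyne is inert.

Step 3
Reactants: 4 N-(2-methylbut-3-yn-2-yl)-N-nitrosoaniline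
Product: 5 1-(2-methylbut-3-yn-2-yl)-1-phenylhydrazine
Conditions: Zn dust (4 equiv), AcOH/H2O, 0 → 15 °C; filtration, cold aq. NH3 work-up; used directly under N2
Reagents that add atoms: none
Why: Dissolving-metal reduction of an N-nitrosamine with zinc in acetic acid, the classical route to 1-alkyl-1-arylhydrazines, converts N=O into NH2 while leaving the terminal alkyne and the C–N bonds untouched, and low temperature with prompt work-up should limit N–N cleavage.

Step 4
Reactants: 5 1-(2-methylbut-3-yn-2-yl)-1-phenylhydrazine (2.2 equiv); 6 glutaraldehyde (1.0 equiv)
Product: 9 3,3'-methylenebis[1-(2-methylbut-3-yn-2-yl)-1H-indole], via bis-hydrazone 7 (not isolated), via mono-indole hydrazone 8 (not isolated)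
Conditions: EtOH, 0 °C → rt (hydrazone formation checked by TLC); then evaporation, degassed AcOH, 70 °C, N2
Reagents that add atoms: none
Why: Each hydrazone arm of 7 tautomerises in acid to its ene-hydrazine, a [3,3]-sigmatropic shift breaks N–N and joins the former aldehyde α-carbon to an ortho carbon of the phenyl ring (C3–C3a), and after rearomatisation the anilino nitrogen adds to the iminium carbon (N1–C2) and the aminal loses ammonia, the first indolisation giving 8 and the second 9. This is a Fischer indole synthesis run twice on one bis-hydrazone, the closest known type being the indolisation of N-alkyl-N-arylhydrazones of aldehydes and of bis-hydrazones of dicarbonyl compounds. Both pyrrole rings close in the same mode, 5-exo-trig attack of nitrogen on the C=N+ carbon, and no stereocentre is formed. Regiochemistry is fixed by the substrate, because each aldehyde carbon has a single α-CH2 (C2 and C4 of the dialdehyde) and the unsubstituted phenyl ring has two equivalent ortho positions, so C3 of glutaraldehyde must end as the bridging CH2. The chemoselectivity needed is complete bis-hydrazone formation before any acid-driven chemistry of a free aldehyde, which a slight excess of a hydrazine with one NH2 group under neutral conditions should secure, together with survival of the N–C(Me)2C≡CH bonds, the alkynes and the acid-sensitive diindolylmethane, which weak acid at moderate temperature and the poorly ionising propargylic substituent should secure. Attack of C2 of the first indole on the remaining hydrazone arm of 8 would have to close a cyclopenta[b]indole ring with the reacting C2=C3 π-bond inside the new ring, a geometrically disfavoured mode that should not compete.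

Step 5
Reactants: 9 3,3'-methylenebis[1-(2-methylbut-3-yn-2-yl)-1H-indole]
Product: 10 polonidine A, 3,3'-methylenebis[1-(2-methylbut-3-en-2-yl)-1H-indole]
Conditions: H2 (1 atm), Lindlar catalyst (Pd/CaCO3, Pb-poisoned), quinoline, EtOAc, rt; stopped after uptake of 2 equiv H2
Reagents that add atoms: none
Why: Lindlar semihydrogenation, in which the poisoned palladium surface with added quinoline binds and reduces the terminal alkynes much faster than the resulting monosubstituted alkenes, should give both 1,1-dimethylallyl groups while the indole rings, the bridging CH2 and the N–C bonds stay untouched; terminal alkenes raise no stereochemical question.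

**Compound list**

1 | aniline | Nc1ccccc1 | starting material
2 | 3-chloro-3-methylbut-1-yne | C#CC(C)(C)Cl | starting material
3 | N-(2-methylbut-3-yn-2-yl)aniline | C#CC(C)(C)Nc1ccccc1 | intermediate
4 | N-(2-methylbut-3-yn-2-yl)-N-nitrosoaniline | C#CC(C)(C)N(N=O)c1ccccc1 | intermediate
5 | 1-(2-methylbut-3-yn-2-yl)-1-phenylhydrazine | C#CC(C)(C)N(N)c1ccccc1 | intermediate
6 | glutaraldehyde (pentanedial) | O=CCCCC=O | starting material
7 | pentanedial bis[N-(2-methylbut-3-yn-2-yl)-N-phenylhydrazone], (E,E) | C#CC(C)(C)N(/N=C/CCC/C=N/N(c1ccccc1)C(C)(C)C#C)c1ccccc1 | intermediate
8 | 3-[1-(2-methylbut-3-yn-2-yl)-1H-indol-3-yl]propanal N-(2-methylbut-3-yn-2-yl)-N-phenylhydrazone, (E) | C#CC(C)(C)n1cc(CC/C=N/N(c2ccccc2)C(C)(C)C#C)c2ccccc21 | intermediate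
9 | 3,3'-methylenebis[1-(2-methylbut-3-yn-2-yl)-1H-indole] | C#CC(C)(C)n1cc(Cc2cn(C(C)(C)C#C)c3ccccc23)c2ccccc21 | intermediate
10 | polonidine A, 3,3'-methylenebis[1-(2-methylbut-3-en-2-yl)-1H-indole] | C=CC(C)(C)n1cc(Cc2cn(C(C)(C)C=C)c3ccccc23)c2ccccc21 | target

**Count**

Total steps: 5. Longest linear sequence: 5 steps (1 → 3 → 4 → 5 → 9 → 10).

**Steps most likely to fail**

1. Step 4. The second indolisation may stall at the mono-indole stage, the tertiary propargylic group may be lost from nitrogen in acid, or the product may fragment or oligomerise at the indol-3-ylmethyl position. The fallback builds the bis-indole from a preformed N-substituted indole and a one-carbon electrophile instead of by indolisation. It sets out from 2, which is coupled with commercial indoline (C1Cc2ccccc2N1) under the conditions of step 1 (CuCl, Et3N, THF, rt) to give 1-(2-methylbut-3-yn-2-yl)indoline F1. Dehydrogenation with DDQ (toluene, rt) should give 1-(2-methylbut-3-yn-2-yl)-1H-indole F2. Two equivalents of F2 and aqueous formaldehyde (C=O) in AcOH at rt should then undergo twofold electrophilic substitution at C3 (hydroxymethylation, ionisation to the 3-methyleneindoleninium ion, capture by the second indole). This comes back to the route at 9.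

2. Step 5. Hydrogenation may run on to ethyl groups, or the two ends may be reduced unevenly, which would give mixtures that differ by two hydrogens and are hard to separate. The fallback sets out from 9 and replaces catalytic hydrogenation by hydrometalation and protonolysis. Hydroboration with dicyclohexylborane (2.2 equiv, THF, 0 °C) should give 3,3'-methylenebis{1-[(E)-4-(dicyclohexylboranyl)-2-methylbut-3-en-2-yl]-1H-indole} F3. Protonolysis of both alkenyl–boron bonds with AcOH (rt) comes back to the route at 10. An alkenylborane cannot be reduced further, so the reduction level is set by the mechanism and not by timing.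

3. Step 3. Over-reduction may cleave the N–N bond (return to 3), zinc(II) may promote addition of the new NH2 group to the neighbouring alkyne, or the free hydrazine may oxidise in air during isolation. The fallback sets out from 4 and avoids the free hydrazine. Compound 4 is reduced with Zn dust in AcOH at 0–10 °C in the presence of 6 (0.5 equiv), so that each hydrazine molecule is condensed to its hydrazone as it forms and never accumulates. Filtration from zinc gives a solution of 7, where the route is rejoined at the acid stage of step 4. This fallback makes no compound outside the list (F0).

**Further compounds**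

F1 | step 4 | 1-(2-methylbut-3-yn-2-yl)indoline | C#CC(C)(C)N1CCc2ccccc21
F2 | step 4 | 1-(2-methylbut-3-yn-2-yl)-1H-indole | C#CC(C)(C)n1ccc2ccccc21
F3 | step 5 | 3,3'-methylenebis{1-[(E)-4-(dicyclohexylboranyl)-2-methylbut-3-en-2-yl]-1H-indole} | C1CCCCC1B(C1CCCCC1)/C=C/C(C)(C)n1cc(Cc2cn(C(C)(C)/C=C/B(C3CCCCC3)C3CCCCC3)c3ccccc23)c2ccccc21
F0 | step 3 | none | none
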